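## The problem

Isoflavan numbering is used: O1, C2, C3, C4, C4a, C5–C8, C8a. Ring A is the benzo ring, ring C the pyran ring, and ring B the aryl group on C3 (C1'–C6').

The target 22 is a chroman whose C3 carries a pentasubstituted ring B: 2'-OMe, 3'-OH, 4'-OH and a 1,1-dimethylallyl group at C5'. Ring A has one hydroxyl, at C7. C3 is the only stereocentre (S). It is a tertiary benzylic C–H carbon with no neighbouring stereocentre to relay from, so a chiral catalyst or reagent must set it; once set it is not acidic and is not endangered later. Three phenols have to be told apart from one another and from the methyl ether: O4' must be free alone at one stage, while O3' and O7 stay masked to the end. The terminal alkene of the side chain would not survive hydrogenation or carbene chemistry, and ortho to a free phenol it cyclizes under strong acid. The catechol oxidizes in air under base. The side chain therefore has to come last and the final deprotection has to be mild. The enabling feature is that C3 is a single carbon that bears ring B and sits between C2 (bound to O1) and C4 (bound to C4a). Without C3, the atoms O1, C2, C4, C4a and C8a form a furan fused to ring A. Ring C is therefore a benzofuran plus one aryl-bearing carbon inserted into its C2=C3 bond.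

## Retrosynthesis

**Side chain and final unmasking (22 ⇒ 21 ⇒ 20 ⇒ 18 + 19).** The two MOM acetals of 22 are cut to give 21. The C5'–C(CH3)2 bond is cut and the five-carbon unit is rejoined through its other end to O4', which gives prenyl ether 20, made from phenol 18 and prenyl bromide 19. Direct C-alkylation would give the linear prenyl isomer without regiocontrol. The [3,3] shift inverts the allyl unit and can end only at C5', because C3' carries oxygen and the para carbon C1' is substituted. Phenol 18 has no alkene, so every hydrogenation and the carbene step can precede it. The forward steps must avoid acid strong enough to cyclize the ortho-allylphenol.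

**Stereocentre (18 ⇒ 17 ⇒ 16).** Phenol 18 comes from benzyl ether 17; benzyl is the one group removable by hydrogenolysis while MOM stays on O3' and O7. The C3–H and C4–H bonds of 17 are cut to give the achiral isoflav-3-ene 16. This puts the only stereochemical event on a flat trisubstituted aryl alkene, the substrate class of iridium P,N hydrogenation catalysts, and not on an enolizable carbonyl compound. The forward step must select one alkene face by the catalyst alone, next to an ortho-methoxy group.

**Oxidation level of ring C (16 ⇒ 15).** The C2–H bond of 16 is cut as hydride, leaving the benzopyrylium salt 15. The precursor is fully aromatic and has no stereochemistry. The forward step must deliver hydride to C2 and not to C4.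

**Ring C (15 ⇒ 4 + 13, through 14).** C2–C3 and C3–C4 are cut, which takes out C3 together with ring B. What remains is 6-(methoxymethoxy)benzofuran 4, and the excised carbon is an arylchlorocarbene stored as chlorodiazirine 13. The neighbouring cuts (O1–C8a etherification, C3–C1' arylation, the deoxybenzoin route) leave a three-carbon chain to be built between the rings. This cut splits the molecule into two simple aromatic halves of similar size and fixes the aryl group on C3 by construction. The forward reaction must add the carbene to the furan C2=C3 bond, and the chlorocyclopropane 14 must open with loss of chloride.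

**Carbene precursor (13 ⇒ 12 ⇒ 10 ⇒ 9).** The diazirine carbon is the former formyl carbon of ring B. The N–N and C–Cl bonds of 13 lead back to amidinium salt 12, whose C–N bond leads to nitrile 10 (through the silylated amidinate 11), and the nitrile leads to aldehyde 9. Each step is a standard functional-group change. All of them must run without strong acid because of the MOM acetal.

**Ring B oxygen pattern (9 ⇒ 8 ⇒ 6 ⇒ 5).** Three O–C bonds are cut in the reverse order of phenol reactivity. Methyl comes off the chelated O2 (9 ⇒ 8), MOM off O3 (8 ⇒ 6, through dianion 7), and benzyl off O4, the most acidic site (6 ⇒ 5). This ends at commercial 2,3,4-trihydroxybenzaldehyde 5. The forward sequence needs regiocontrol from acidity and chelation alone.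

**Ring A partner (4 ⇒ 2 ⇒ 1).** The furan C2=C3 bond of 4 is traced to the ketone of 2 by reduction and dehydration through alcohol 3. The MOM ether is traced to commercial 6-hydroxybenzofuran-3(2H)-one 1.

## Roads not taken

Alternative 1: The cut removes four ring A bonds at once (C4a–C5, C7–C8, C4a–C8a, C6–C7). It leads to the open-chain (S)-vinyl diazoketone A2, whose chain already holds C2, C3 with ring B, C4 and an ethynyl ether on O1. In the forward direction light would trigger a Wolff rearrangement to a vinylketene. [2+2] addition to the tethered alkyne, four-electron opening of the cyclobutenone, six-electron closure and tautomerization would give phenol A1, with rings A and C formed together.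
- Merits: four bonds and two rings in one step, against two bonds and one ring in the chosen plan. The C7 hydroxyl is born free and at the right carbon. Ring B arrives complete, so no late Claisen step is needed.
- Weak points: A2 is much harder to make than 4 and 13. It combines a polymerization-prone vinyl ketone, a diazo group that needs deacylative diazo transfer, and an ethynyl ether with a β-hydrogen that is liable to thermal loss of ketene. Its stereocentre must be set separately in an acyclic chain, since the cascade creates none. The side-chain alkene competes for the ketene, and the tethered mode in which the first [2+2] also closes ring C has no close model.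
- Comparison: this road is better in bond economy and in needing no protecting group on O7. The chosen plan sets against it two precursors that are each a few standard steps from cheap aromatics, and a stereocentre set by an established catalytic hydrogenation.

Alternative 2: The cut is the aryl ether bond O1–C8a. The key step is an intramolecular Ullmann-type O-arylation of the prochiral diol A4 with CuI and a chiral diamine. One of the two enantiotopic CH2OH groups displaces the aryl bromide, closes ring C and makes C3 a quaternary stereocentre in A3.
- Merits: the reaction class is precedented for 2-substituted 2-(2-halobenzyl)propane-1,3-diols, so this key step stands on firmer ground than the chosen one. The stereocentre is made in the ring-forming event, and ring B arrives complete.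
- Weak points: A3 has one carbon too many. The hydroxymethyl group would have to be removed with retention, in practice by oxidation and decarbonylation with RhCl(PPh3)3. The alkylrhodium formed after CO loss is tertiary, benzylic and flanked by β-hydrogens at C2 and C4, so β-hydride elimination to an isoflavene, with loss of the stereocentre, is a real threat. The side-chain alkene meets the same metal. A4 needs a quaternary carbon bearing a di-ortho-substituted aryl group, and the desymmetrization is untested with so bulky a group.
- Comparison: this key step is safer and is itself enantioselective, which the chosen key step is not. The chosen plan sets against it a key product 15 with exactly the carbon skeleton of the target, and a C3 made directly as the tertiary C–H centre.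

Alternative 3: The cuts are C3–C4 and the acyl bond between O1 and C2. A chiral isothiourea would be acylated by the activated ester A6. The derived ammonium enolate would add through C3 to the methide carbon of the ortho-quinone methide A7, formed in situ, and the phenoxide would then release the catalyst to give lactone A5.
- Merits: a convergent organocatalytic step of a known type that forms two bonds, ring C and the stereocentre together. Ring B carries its side chain from the start, so the endgame is only lactone reduction, re-closure and deprotection. The total step count is probably equal to or lower than that of the chosen plan.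
- Weak points: the stereocentre of A5 is α to a lactone carbonyl and an aryl ring. It is acidic, is formed under basic conditions and must survive the hydride reduction. A7 has an unsubstituted methide carbon, so it is more reactive and more prone to self-condensation than the substituted methides on which this chemistry is usually run. With no second stereocentre, all selectivity rests on facial control at a hindered, ortho-methoxy-substituted enolate carbon.
- Comparison: in convergence, in setting C3 during bond formation and probably in step count, this road is at least as good as the chosen one. Both need reductive adjustment of ring C after the key step. The chosen plan sets against it a configurationally secure stereocentre, made after all base-mediated chemistry on a substrate with no acidic C–H, and a route that never carries an alkene-bearing ring B through enolate chemistry.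

Key step: step 9

Assumption: the (R)-enantiomer of the tBu-PHOX ligand is taken to deliver H2 to the face of 16 that gives (S)-17; if the sense of induction is the opposite, the (S)-ligand is used and nothing else changes (cod = cycloocta-1,5-diene; tBu-PHOX = 4-tert-butyl-2-[2-(diphenylphosphanyl)phenyl]-4,5-dihydrooxazole; BArF = tetrakis[3,5-bis(trifluoromethyl)phenyl]borate).

## Route

Step 1
Reactants: 1 6-hydroxybenzofuran-3(2H)-one
Product: 2 6-(methoxymethoxy)benzofuran-3(2H)-one
Conditions: MOMCl, iPr2NEt, CH2Cl2, 0 °C → rt
Reagents that add atoms: chloromethyl methyl ether, COCCl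
Why: Williamson-type O-alkylation of the phenol, the most acidic site (para to the ketone); the amine base is too weak to enolize C2, so aldol self-condensation of the coumaranone is avoided.

Step 2
Reactants: 2 6-(methoxymethoxy)benzofuran-3(2H)-one
Product: 4 6-(methoxymethoxy)benzofuran, via 6-(methoxymethoxy)-2,3-dihydrobenzofuran-3-ol 3 (not isolated)
Conditions: NaBH4, MeOH/THF, 0 °C; then 1 M HCl (aq) to pH 2, rt, 20 min
Reagents that add atoms: none
Why: Borohydride reduction of the aryl ketone, then acid-promoted dehydration; the 2,4-dioxygenated benzylic alcohol ionizes easily and the elimination gains furan aromaticity, so brief contact with dilute acid should suffice and the aryl MOM ether should tolerate it.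

Step 3
Reactants: 5 2,3,4-trihydroxybenzaldehyde
Product: 6 4-(benzyloxy)-2,3-dihydroxybenzaldehyde
Conditions: BnBr (1.0 equiv), NaHCO3, NaI (cat.), DMF, 40 °C, N2
Reagents that add atoms: benzyl bromide, BrCc1ccccc1
Why: Regioselective Williamson etherification: the 4-OH, para to the formyl group, is the most acidic and is the one deprotonated by hydrogencarbonate, while the 2-OH is tied up in a hydrogen bond to the carbonyl group.

Step 4
Reactants: 6 4-(benzyloxy)-2,3-dihydroxybenzaldehyde
Product: 8 4-(benzyloxy)-2-hydroxy-3-(methoxymethoxy)benzaldehyde, via disodium 3-(benzyloxy)-6-formylbenzene-1,2-diolate 7 (not isolated)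
Conditions: NaH (2.1 equiv), DMF, 0 °C; then MOMCl (1.0 equiv), 0 °C
Reagents that add atoms: chloromethyl methyl ether, COCCl
Why: Dianion alkylation: the 2-oxide is delocalized into and chelated by the formyl group, so the more basic 3-oxide should take the single equivalent of electrophile, the selectivity known for 2,3-dihydroxybenzaldehydes.

Step 5
Reactants: 8 4-(benzyloxy)-2-hydroxy-3-(methoxymethoxy)benzaldehyde
Product: 9 4-(benzyloxy)-2-methoxy-3-(methoxymethoxy)benzaldehyde
Conditions: MeI, K2CO3, DMF, rt → 40 °C
Reagents that add atoms: iodomethane, CI
Why: Williamson methylation of the last, chelated phenol; no other nucleophilic site remains.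

Step 6
Reactants: 9 4-(benzyloxy)-2-methoxy-3-(methoxymethoxy)benzaldehyde
Product: 10 4-(benzyloxy)-2-methoxy-3-(methoxymethoxy)benzonitrile
Conditions: I2, NH3 (28% aq), THF, rt
Reagents that add atoms: ammonia, N
Why: One-pot oxidative conversion of an aldehyde into a nitrile (condensation with ammonia, dehydrogenation by iodine); the medium stays basic, which spares the MOM acetal and the benzyl ether, and aryl ethers are not iodinated under these conditions.

Step 7
Reactants: 10 4-(benzyloxy)-2-methoxy-3-(methoxymethoxy)benzonitrile
Product: 12 4-(benzyloxy)-2-methoxy-3-(methoxymethoxy)benzamidinium chloride, via lithium N,N'-bis(trimethylsilyl)benzamidinate 11 (not isolated)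
Conditions: LiHMDS, THF, 0 °C → rt; then NH4Cl, MeOH, 0 °C → rt
Reagents that add atoms: lithium hexamethyldisilazide, [Li+].C[Si](C)(C)[N-][Si](C)(C)C; ammonium chloride, [NH4+].[Cl-]
Why: Addition of the silylamide to the nitrile gives the silylated amidinate; methanolysis with ammonium chloride as the only proton source should give the amidinium salt without the strong acid of a Pinner reaction, which would cleave the MOM ether.

Step 8
Reactants: 12 4-(benzyloxy)-2-methoxy-3-(methoxymethoxy)benzamidinium chloride
Product: 13 3-[4-(benzyloxy)-2-methoxy-3-(methoxymethoxy)phenyl]-3-chloro-3H-diazirine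
Conditions: NaOCl (aq), LiCl, DMSO/MTBE, 0 °C, dark; cold extractive work-up, used at once
Reagents that add atoms: sodium hypochlorite, [Na+].[O-]Cl; lithium chloride, [Li+].[Cl-]
Why: Graham oxidation: hypochlorite N-chlorinates the amidine, base-induced N–N closure forms the three-membered ring and chloride ends on carbon; donor-substituted aryl chlorodiazirines ionize and lose N2 easily, hence the cold, dark handling and immediate use.

Step 9
Reactants: 4 6-(methoxymethoxy)benzofuran; 13 3-[4-(benzyloxy)-2-methoxy-3-(methoxymethoxy)phenyl]-3-chloro-3H-diazirine
Product: 15 3-[4-(benzyloxy)-2-methoxy-3-(methoxymethoxy)phenyl]-7-(methoxymethoxy)chromenylium chloride, via chlorocyclopropane adduct 14 (not isolated)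
Conditions: 13 (1.5 equiv, added over 2 h), 4 (0.3 M), 2,6-di-tert-butyl-4-methylpyridine (0.2 equiv), 4 Å MS, MeCN, 45 °C, dark; then Et2O, 0 °C; crude salt taken on directly
Reagents that add atoms: none
Why: Proposed new method: warming expels N2 from 13, and the singlet arylchlorocarbene adds to the enol-ether-like C2=C3 bond of 4, whose 6-alkoxy group (para to C3a) stabilizes the developing benzylic charge, to give chlorocyclopropane 14. Ionization of the C–Cl bond, assisted by the 2,4-dioxygenated aryl group on the same carbon and by the ring oxygen, is coupled with disrotatory cleavage of the former furan C2–C3 bond, so the carbene carbon becomes C3 between C2 and C4 of the aromatic benzopyrylium ion 15. The closest known reaction type is the Ciamician–Dennstedt-type one-carbon insertion of arylchlorocarbenes from chlorodiazirines into pyrroles and indoles, together with dihalocarbene ring enlargements of electron-rich five-membered heteroarenes; an aryl(chloro)carbene has not been shown to do this on a benzofuran. Ring C is not closed by cyclization but arises by ring expansion: a [2+1] cycloaddition followed by a two-electron electrocyclic opening of the cyclopropyl chloride to the allyl-type oxocarbenium ion, which enlarges the furan to the six-membered pyrylium ring. No stereocentre is formed, since C2, C3 and C4 are all trigonal in 15, and both diastereomers of 14 should converge on 15 because the donor aryl group allows stepwise ionization where the concerted path is geometrically barred. The step needs site selectivity for the furan C2=C3 bond over the benzo ring, the ether oxygens and the C–H bonds of the carbene's own ortho-methoxy group, and the carbene must be trapped before it meets 13 or a second carbene; the high nucleophilicity of the 6-alkoxybenzofuran π bond, a high concentration of 4 and slow dosing of 13 are relied on for this, and the position of ring B is not in question because the carbene carbon can only become C3. The hindered pyridine base and the sieves keep adventitious HCl away from the MOM acetals without adding to the cation.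

Step 10
Reactants: 15 3-[4-(benzyloxy)-2-methoxy-3-(methoxymethoxy)phenyl]-7-(methoxymethoxy)chromenylium chloride
Product: 16 3-[4-(benzyloxy)-2-methoxy-3-(methoxymethoxy)phenyl]-7-(methoxymethoxy)-2H-chromene
Conditions: NaBH4, MeCN/EtOH, −30 → 0 °C
Reagents that add atoms: none
Why: Borohydride reduction of a benzopyrylium salt: hydride should add at C2, the carbon next to the oxonium centre with the largest positive charge, which leaves the C3=C4 bond conjugated with both aryl rings.

Step 11
Reactants: 16 3-[4-(benzyloxy)-2-methoxy-3-(methoxymethoxy)phenyl]-7-(methoxymethoxy)-2H-chromene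
Product: 17 (3S)-3-[4-(benzyloxy)-2-methoxy-3-(methoxymethoxy)phenyl]-7-(methoxymethoxy)-3,4-dihydro-2H-chromene
Conditions: H2 (50 bar), [Ir(cod)((R)-tBu-PHOX)]BArF (2 mol%), CH2Cl2, rt
Reagents that add atoms: none
Why: Iridium-catalysed asymmetric hydrogenation of a trisubstituted aryl alkene with a P,N ligand, a reaction class established for 3-aryl-2H-chromenes; the chiral ligand differentiates the two faces of C3=C4 and sets C3 as S, and the benzyl and MOM ethers are inert to this catalyst.

Step 12
Reactants: 17 (3S)-3-[4-(benzyloxy)-2-methoxy-3-(methoxymethoxy)phenyl]-7-(methoxymethoxy)-3,4-dihydro-2H-chromene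
Product: 18 3-methoxy-2-(methoxymethoxy)-4-[(3S)-7-(methoxymethoxy)-3,4-dihydro-2H-chromen-3-yl]phenol
Conditions: H2 (1 atm), Pd/C (10%), EtOAc/EtOH, rt
Reagents that add atoms: none
Why: Hydrogenolysis of the benzyl ether frees only O4'; the MOM acetals and the chroman are inert, and C3 carries no benzylic C–O bond and no acidic hydrogen, so its configuration is kept.

Step 13
Reactants: 18 3-methoxy-2-(methoxymethoxy)-4-[(3S)-7-(methoxymethoxy)-3,4-dihydro-2H-chromen-3-yl]phenol; 19 prenyl bromide (1-bromo-3-methylbut-2-ene)
Product: 20 (3S)-3-[2-methoxy-3-(methoxymethoxy)-4-(3-methylbut-2-enyloxy)phenyl]-7-(methoxymethoxy)-3,4-dihydro-2H-chromene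
Conditions: K2CO3, acetone, 56 °C
Reagents that add atoms: none
Why: Williamson O-prenylation of the single free phenol; carbonate in acetone favours O- over C-alkylation.

Step 14
Reactants: 20 (3S)-3-[2-methoxy-3-(methoxymethoxy)-4-(3-methylbut-2-enyloxy)phenyl]-7-(methoxymethoxy)-3,4-dihydro-2H-chromene
Product: 21 3-methoxy-2-(methoxymethoxy)-4-[(3S)-7-(methoxymethoxy)-3,4-dihydro-2H-chromen-3-yl]-6-(2-methylbut-3-en-2-yl)phenol
Conditions: PhNEt2, 190 °C, sealed tube, Ar
Reagents that add atoms: none
Why: Aromatic Claisen rearrangement: the [3,3] shift can end only at C5', since C3' carries the OMOM group and the para carbon is substituted, and it inverts the allyl unit so that the prenyl ether gives the 1,1-dimethylallyl group; the amine solvent buffers the new phenol against acid-induced cyclization.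

Step 15
Reactants: 21 3-methoxy-2-(methoxymethoxy)-4-[(3S)-7-(methoxymethoxy)-3,4-dihydro-2H-chromen-3-yl]-6-(2-methylbut-3-en-2-yl)phenol
Product: 22 3-methoxy-4-[(3S)-7-hydroxy-3,4-dihydro-2H-chromen-3-yl]-6-(2-methylbut-3-en-2-yl)benzene-1,2-diol
Conditions: HCl (1.25 M in MeOH), 0 °C → rt, Ar
Reagents that add atoms: none
Why: Acid-catalysed acetal exchange removes both MOM groups as dimethoxymethane; the monosubstituted alkene is not protonated by dilute methanolic HCl at room temperature (ortho-(1,1-dimethylallyl)phenols are known to survive such deprotections), and C3 cannot epimerize.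

## Compound list

1 | 6-hydroxybenzofuran-3(2H)-one | O=C1COc2cc(O)ccc12 | starting material
2 | 6-(methoxymethoxy)benzofuran-3(2H)-one | O=C1COc2cc(OCOC)ccc12 | intermediate
3 | 6-(methoxymethoxy)-2,3-dihydrobenzofuran-3-ol (racemic) | OC1COc2cc(OCOC)ccc12 | intermediate
4 | 6-(methoxymethoxy)benzofuran | COCOc1ccc2ccoc2c1 | intermediate
5 | 2,3,4-trihydroxybenzaldehyde | O=Cc1ccc(O)c(O)c1O | starting material
6 | 4-(benzyloxy)-2,3-dihydroxybenzaldehyde | O=Cc1ccc(OCc2ccccc2)c(O)c1O | intermediate
7 | disodium 3-(benzyloxy)-6-formylbenzene-1,2-diolate | [Na+].[Na+].O=Cc1ccc(OCc2ccccc2)c([O-])c1[O-] | intermediate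
8 | 4-(benzyloxy)-2-hydroxy-3-(methoxymethoxy)benzaldehyde | O=Cc1ccc(OCc2ccccc2)c(OCOC)c1O | intermediate
9 | 4-(benzyloxy)-2-methoxy-3-(methoxymethoxy)benzaldehyde | O=Cc1ccc(OCc2ccccc2)c(OCOC)c1OC | intermediate
10 | 4-(benzyloxy)-2-methoxy-3-(methoxymethoxy)benzonitrile | N#Cc1ccc(OCc2ccccc2)c(OCOC)c1OC | intermediate
11 | lithium N,N'-bis(trimethylsilyl)-4-(benzyloxy)-2-methoxy-3-(methoxymethoxy)benzamidinate | [Li]N(C(=N[Si](C)(C)C)c1ccc(OCc2ccccc2)c(OCOC)c1OC)[Si](C)(C)C | intermediate
12 | 4-(benzyloxy)-2-methoxy-3-(methoxymethoxy)benzamidinium chloride | [Cl-].NC(=[NH2+])c1ccc(OCc2ccccc2)c(OCOC)c1OC | intermediate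
13 | 3-[4-(benzyloxy)-2-methoxy-3-(methoxymethoxy)phenyl]-3-chloro-3H-diazirine | ClC1(N=N1)c1ccc(OCc2ccccc2)c(OCOC)c1OC | intermediate
14 | 1-[4-(benzyloxy)-2-methoxy-3-(methoxymethoxy)phenyl]-1-chloro-4-(methoxymethoxy)-1a,6b-dihydro-1H-cyclopropa[b]benzofuran (racemic, both C1 epimers) | ClC1(c2ccc(OCc3ccccc3)c(OCOC)c2OC)C2Oc3cc(OCOC)ccc3C12 | intermediate
15 | 3-[4-(benzyloxy)-2-methoxy-3-(methoxymethoxy)phenyl]-7-(methoxymethoxy)chromenylium chloride | [Cl-].COCOc1ccc2cc(-c3ccc(OCc4ccccc4)c(OCOC)c3OC)c[o+]c2c1 | intermediate
16 | 3-[4-(benzyloxy)-2-methoxy-3-(methoxymethoxy)phenyl]-7-(methoxymethoxy)-2H-chromene | COCOc1ccc2C=C(COc2c1)c1ccc(OCc2ccccc2)c(OCOC)c1OC | intermediate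
17 | (3S)-3-[4-(benzyloxy)-2-methoxy-3-(methoxymethoxy)phenyl]-7-(methoxymethoxy)-3,4-dihydro-2H-chromene | COCOc1c(OCc2ccccc2)ccc([C@H]3COc4cc(OCOC)ccc4C3)c1OC | intermediate
18 | 3-methoxy-2-(methoxymethoxy)-4-[(3S)-7-(methoxymethoxy)-3,4-dihydro-2H-chromen-3-yl]phenol | COCOc1c(O)ccc([C@H]2COc3cc(OCOC)ccc3C2)c1OC | intermediate
19 | prenyl bromide (1-bromo-3-methylbut-2-ene) | CC(C)=CCBr | starting material
20 | (3S)-3-[2-methoxy-3-(methoxymethoxy)-4-(3-methylbut-2-enyloxy)phenyl]-7-(methoxymethoxy)-3,4-dihydro-2H-chromene | COCOc1c(OCC=C(C)C)ccc([C@H]2COc3cc(OCOC)ccc3C2)c1OC | intermediate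
21 | 3-methoxy-2-(methoxymethoxy)-4-[(3S)-7-(methoxymethoxy)-3,4-dihydro-2H-chromen-3-yl]-6-(2-methylbut-3-en-2-yl)phenol | C=CC(C)(C)c1cc([C@H]2COc3cc(OCOC)ccc3C2)c(OC)c(OCOC)c1O | intermediate
22 | 3-methoxy-4-[(3S)-7-hydroxy-3,4-dihydro-2H-chromen-3-yl]-6-(2-methylbut-3-en-2-yl)benzene-1,2-diol (CNP0167796.2) | C=CC(C)(C)c1cc([C@H]2COc3cc(O)ccc3C2)c(OC)c(O)c1O | target

## Step count and risks

Total: 15 steps. Longest linear sequence: 13 steps (5 to 22, steps 3–15). The ring A branch (steps 1–2) joins at step 9.

**Step 9 (key step, proposed new method).** The preparation and handling of 13 in step 8 belong to the same risk.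
- Most likely failures: loss of the donor-substituted diazirine by ionization or early N2 extrusion; diversion of the carbene into azine formation or into C–H insertion at its own ortho-methoxy group; slow addition, because carbene and alkene are both electron-rich; and consumption of the pyrylium ion by residual benzofuran or moisture.
- Fallback (known chemistry), from aldehyde 9 back to 16:
  - Chloroform and DBU would add to 9 to give 1-[4-(benzyloxy)-2-methoxy-3-(methoxymethoxy)phenyl]-2,2,2-trichloroethanol F1.
  - NaBH4 in aqueous NaOH/tert-butanol (reductive Jocic–Reeve homologation) would convert it into [4-(benzyloxy)-2-methoxy-3-(methoxymethoxy)phenyl]acetic acid F2.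
  - Commercial 2,4-dihydroxybenzaldehyde F3 would be protected at its non-chelated 4-OH (MOMCl, K2CO3, acetone) to give 2-hydroxy-4-(methoxymethoxy)benzaldehyde F4.
  - Perkin condensation of F2 with F4 (Ac2O, Et3N, 110 °C) would give 3-[4-(benzyloxy)-2-methoxy-3-(methoxymethoxy)phenyl]-7-(methoxymethoxy)-2H-chromen-2-one F5.
  - DIBAL-H would reduce the lactone to (2Z)-2-[4-(benzyloxy)-2-methoxy-3-(methoxymethoxy)phenyl]-3-[2-hydroxy-4-(methoxymethoxy)phenyl]prop-2-en-1-ol F6.
  - Mitsunobu etherification (PPh3, DIAD, THF) would close ring C to give 16, where the route resumes at step 11.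

**Step 10.**
- Most likely failures: hydride delivery to C4 as well as C2, giving a mixture of alkene isomers; hydrolytic ring opening of the cation before reduction.
- Fallback, from 15 back to 16: the salt would be hydrolysed on purpose (aqueous NaHCO3) to the pseudobase 3-[4-(benzyloxy)-2-methoxy-3-(methoxymethoxy)phenyl]-7-(methoxymethoxy)-2H-chromen-2-ol F7. NaBH4 would reduce its open hydroxy-enal tautomer, where hydride can reach only the former C2, to give the allylic alcohol F6. The Mitsunobu closure described above would then give 16.

**Step 11.**
- Most likely failures: poor facial selectivity or slow turnover, because the ortho-methoxy group of ring B crowds the alkene; partial loss of MOM groups through acidic iridium hydride species.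
- Fallback, from 16 back to 18: hydrogenation over Pd/C would saturate the alkene and cleave the benzyl ether in one operation, giving racemic 3-methoxy-2-(methoxymethoxy)-4-[7-(methoxymethoxy)-3,4-dihydro-2H-chromen-3-yl]phenol F8. Preparative chromatography on a chiral stationary phase would give 18.

**Step 14.**
- Most likely failures: further reaction of the product at 190 °C, namely abnormal Claisen rearrangement of the side chain, addition of the new phenol to the alkene, or loss of the five-carbon unit.
- Fallback, from 18 back to 21: amine-catalysed ortho-bromination (NBS, iPr2NH cat., CH2Cl2, low temperature) would give 6-bromo-3-methoxy-2-(methoxymethoxy)-4-[(3S)-7-(methoxymethoxy)-3,4-dihydro-2H-chromen-3-yl]phenol F9. A γ-selective Suzuki–Miyaura coupling with 3,3-dimethylallylboronic acid pinacol ester (Pd(OAc)2, bulky biarylphosphine, K3PO4, THF/H2O) would then give 21 without any thermal step.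

**Step 4.**
- Most likely failures: incomplete regiocontrol, with MOM transfer to O2 or to both oxygens, because MOMCl is a very reactive, unselective electrophile.
- Fallback, from 5 back to 9:
  - Dichlorodiphenylmethane (170 °C) would tie O3 and O4 into the ketal 4-hydroxy-2,2-diphenyl-1,3-benzodioxole-5-carbaldehyde F10.
  - Methylation (MeI, K2CO3) would give 4-methoxy-2,2-diphenyl-1,3-benzodioxole-5-carbaldehyde F11.
  - Aqueous acetic acid would release 3,4-dihydroxy-2-methoxybenzaldehyde F12.
  - Benzylation at the more acidic 4-OH (BnBr, NaHCO3) would give 4-(benzyloxy)-3-hydroxy-2-methoxybenzaldehyde F13.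
  - MOMCl/iPr2NEt would then give 9.

## Further compounds

F1 | step 9 | 1-[4-(benzyloxy)-2-methoxy-3-(methoxymethoxy)phenyl]-2,2,2-trichloroethanol (racemic) | OC(c1ccc(OCc2ccccc2)c(OCOC)c1OC)C(Cl)(Cl)Cl
F2 | step 9 | [4-(benzyloxy)-2-methoxy-3-(methoxymethoxy)phenyl]acetic acid | OC(=O)Cc1ccc(OCc2ccccc2)c(OCOC)c1OC
F3 | step 9 | 2,4-dihydroxybenzaldehyde | O=Cc1ccc(O)cc1O
F4 | step 9 | 2-hydroxy-4-(methoxymethoxy)benzaldehyde | O=Cc1ccc(OCOC)cc1O
F5 | step 9 | 3-[4-(benzyloxy)-2-methoxy-3-(methoxymethoxy)phenyl]-7-(methoxymethoxy)-2H-chromen-2-one | COCOc1ccc2C=C(C(=O)Oc2c1)c1ccc(OCc2ccccc2)c(OCOC)c1OC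
F6 | step 9 | (2Z)-2-[4-(benzyloxy)-2-methoxy-3-(methoxymethoxy)phenyl]-3-[2-hydroxy-4-(methoxymethoxy)phenyl]prop-2-en-1-ol | OC/C(c1ccc(OCc2ccccc2)c(OCOC)c1OC)=C\c1ccc(OCOC)cc1O
F7 | step 10 | 3-[4-(benzyloxy)-2-methoxy-3-(methoxymethoxy)phenyl]-7-(methoxymethoxy)-2H-chromen-2-ol (racemic) | COCOc1ccc2C=C(C(O)Oc2c1)c1ccc(OCc2ccccc2)c(OCOC)c1OC
F8 | step 11 | racemic 3-methoxy-2-(methoxymethoxy)-4-[7-(methoxymethoxy)-3,4-dihydro-2H-chromen-3-yl]phenol | COCOc1c(O)ccc(C2COc3cc(OCOC)ccc3C2)c1OC
F9 | step 14 | 6-bromo-3-methoxy-2-(methoxymethoxy)-4-[(3S)-7-(methoxymethoxy)-3,4-dihydro-2H-chromen-3-yl]phenol | COCOc1c(O)c(Br)cc([C@H]2COc3cc(OCOC)ccc3C2)c1OC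
F10 | step 4 | 4-hydroxy-2,2-diphenyl-1,3-benzodioxole-5-carbaldehyde | O=Cc1ccc2OC(c3ccccc3)(c3ccccc3)Oc2c1O
F11 | step 4 | 4-methoxy-2,2-diphenyl-1,3-benzodioxole-5-carbaldehyde | O=Cc1ccc2OC(c3ccccc3)(c3ccccc3)Oc2c1OC
F12 | step 4 | 3,4-dihydroxy-2-methoxybenzaldehyde | O=Cc1ccc(O)c(O)c1OC
F13 | step 4 | 4-(benzyloxy)-3-hydroxy-2-methoxybenzaldehyde | O=Cc1ccc(OCc2ccccc2)c(O)c1OC
A1 | alternative 1 | (3S)-3-[2-methoxy-3,4-bis(methoxymethoxy)-5-(2-methylbut-3-en-2-yl)phenyl]-3,4-dihydro-2H-chromen-7-ol | C=CC(C)(C)c1cc([C@H]2COc3cc(O)ccc3C2)c(OC)c(OCOC)c1OCOC
A2 | alternative 1 | (6S)-4-diazo-7-(ethynyloxy)-6-[2-methoxy-3,4-bis(methoxymethoxy)-5-(2-methylbut-3-en-2-yl)phenyl]hept-1-en-3-one | C=CC(=O)C(=[N+]=[N-])C[C@H](COC#C)c1cc(C(C)(C)C=C)c(OCOC)c(OCOC)c1OC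
A3 | alternative 2 | {3-[2-methoxy-3,4-bis(methoxymethoxy)-5-(2-methylbut-3-en-2-yl)phenyl]-7-(methoxymethoxy)-3,4-dihydro-2H-chromen-3-yl}methanol, CH2OH in place of the C3 hydrogen, configuration as in the SMILES | C=CC(C)(C)c1cc([C@@]2(CO)COc3cc(OCOC)ccc3C2)c(OC)c(OCOC)c1OCOC
A4 | alternative 2 | 2-[2-bromo-4-(methoxymethoxy)benzyl]-2-[2-methoxy-3,4-bis(methoxymethoxy)-5-(2-methylbut-3-en-2-yl)phenyl]propane-1,3-diol | C=CC(C)(C)c1cc(C(CO)(CO)Cc2ccc(OCOC)cc2Br)c(OC)c(OCOC)c1OCOC
A5 | alternative 3 | (3S)-3-[2-methoxy-3,4-bis(methoxymethoxy)-5-(2-methylbut-3-en-2-yl)phenyl]-7-(methoxymethoxy)-3,4-dihydro-2H-chromen-2-one | C=CC(C)(C)c1cc([C@H]2C(=O)Oc3cc(OCOC)ccc3C2)c(OC)c(OCOC)c1OCOC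
A6 | alternative 3 | 4-nitrophenyl [2-methoxy-3,4-bis(methoxymethoxy)-5-(2-methylbut-3-en-2-yl)phenyl]acetate | C=CC(C)(C)c1cc(CC(=O)Oc2ccc(cc2)[N+](=O)[O-])c(OC)c(OCOC)c1OCOC
A7 | alternative 3 | 3-(methoxymethoxy)-6-methylidenecyclohexa-2,4-dien-1-one | C=C1C=CC(OCOC)=CC1=O
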